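## Assumptions

- The ring alkenes are as drawn in the target SMILES: the b=c enal alkene is cis in the ring (Z) and the e=f trisubstituted alkene is trans in the ring (E).
- The chiral catalyst, ligand and enzyme variants named below are assumed to be available and to deliver the stated configurations (the enzyme variant is chosen from a panel).
- Numbered compounds are substrates and coupling partners. Atom-transferring reagents are given with SMILES in the "Reagents that add atoms" field and are not numbered.
- Ring atom labels used throughout:
  - a = CH(CH2OAc)
  - b = C(CHO)=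
  - c = =CH
  - d = CH2
  - e = =CH
  - f = C(CH3)=
  - g = CH2
  - h = CH(OH)
  - i = ring CH that carries the side chain
  - C* = CH(CH3) in the side chain

## Retrosynthetic overview

1. Target **23** comes from MnO2 oxidation of an allylic alcohol and lipase acetylation of the primary OH. Both operations are done on the nine-membered carbocycle.
2. The only ring is formed by RCM of diene **18** (Z-trisubstituted b=c). The E-trisubstituted e=f alkene is already present in the acyclic precursor.
3. The skipped diene comes from Zr-catalysed carboalumination and Cu-allylation of a homopropargylic silyl ether. The h-OH comes from ketoreductase reduction of ketone **10**.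
4. The i/a/C* stereotriad comes from an enamine Michael addition of (S)-citronellal (from geraniol by Ru-BINAP hydrogenation) to an alkylidene malonate. The malonate becomes the α-methylene ester used for RCM.
5. Ring formation: one ring, the nine-membered carbocycle, closed in Step 14.

## Route

**Step 1**
Reactants: **1** geraniol
Product: **2** (S)-citronellol
Conditions: H2 (100 atm), Ru(OAc)2[(R)-BINAP] (0.1 mol%), MeOH, 20 °C
Reagents that add atoms: none
Why: Noyori asymmetric hydrogenation; the allylic alcohol directs reduction of the C2=C3 alkene only, and the ligand enantiomer sets C3 as (S), which becomes C* (the (S)-ligand would give (R)).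

**Step 2**
Reactants: **2**
Product: **3** (S)-citronellal
Conditions: TEMPO (5 mol%), PhI(OAc)2, CH2Cl2, 20 °C
Reagents that add atoms: none
Why: TEMPO/BAIB oxidation of the primary alcohol leaves the trisubstituted alkene intact, and the stereocentre is β to the carbonyl so it cannot epimerise.

**Step 3**
Reactants: **4** (tert-butyldimethylsilyloxy)acetaldehyde; **5** dimethyl malonate
Product: **6** dimethyl 2-[2-(TBSO)ethylidene]malonate
Conditions: piperidine (5 mol%), AcOH (5 mol%), 4 Å MS, CH2Cl2, 0 → 20 °C
Reagents that add atoms: none beyond numbered reactants **4** and **5**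
Why: Knoevenagel condensation gives the activated, achiral Michael acceptor.

**Step 4**
Reactants: **3**; **6**
Product: **7** dimethyl 2-[(1R,2R,3S)-1-(TBSO-methyl)-2-formyl-3,7-dimethyloct-6-en-1-yl]malonate
Conditions: (S)-diphenylprolinol TMS ether (10 mol%), PhCO2H (10 mol%), toluene, 0 → 20 °C, 48 h
Reagents that add atoms: none beyond numbered reactants
Why: Hayashi–Jørgensen enamine Michael addition; the enamine of **3** adds through a synclinal transition state with one face shielded by the catalyst, giving the syn adduct with i (R) and a (R), and the existing C* (S) is assumed to be the matched partner.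

**Step 5**
Reactants: **7**; **8** propargyl bromide
Product: **9** homopropargylic alcohols (epimeric at h, about 1:1)
Conditions: Zn dust (3 equiv), THF / sat. aq. NH4Cl, 0 → 20 °C
Reagents that add atoms: propargyl bromide (8), C#CCBr (adds the propargyl unit that becomes g/f/e)
Why: Barbier-type propargylation is chemoselective for the aldehyde over the malonate; the new carbinol is deliberately unselective because both epimers converge in Steps 6–7.

**Step 6**
Reactants: **9**
Product: **10** ketone at h
Conditions: Dess–Martin periodinane, NaHCO3, CH2Cl2, 0 → 20 °C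
Reagents that add atoms: none
Why: DMP oxidation removes the unwanted carbinol stereochemistry, and the buffered, short reaction avoids epimerisation at i.

**Step 7**
Reactants: **10**
Product: **11** (h = S) homopropargylic alcohol
Conditions: ketoreductase (Prelog-type, (S)-selective, from a screening panel), NADP+ (0.5 mol%), iPrOH (20% v/v) as terminal reductant, 100 mM K-phosphate pH 7.0, DMSO (10%), 30 °C, 24 h
Reagents that add atoms: none
Why: Enzymatic ketone reduction delivers hydride to one face only, giving the (S)-alcohol under enzyme control and leaving i, a and C* untouched.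

**Step 8**
Reactants: **11**
Product: **12** h-OTBS ether
Conditions: TBSOTf (1.5 equiv), 2,6-lutidine, CH2Cl2, −78 → 0 °C
Reagents that add atoms: TBSOTf, C[Si](C)(OS(=O)(=O)C(F)(F)F)C(C)(C)C (adds TBS)
Why: Silylation protects the hindered secondary alcohol, which prevents δ-lactonisation onto the malonate and consumption of organometallics later; no stereocentre is touched.

**Step 9**
Reactants: **12**
Product: **13** methyl ester (a–CH2–CO2Me)
Conditions: LiCl (5 equiv), H2O (2 equiv), DMSO, 150 °C
Reagents that add atoms: none
Why: Krapcho dealkoxycarbonylation removes one ester; it is done after the ketone has been reduced, so there is no retro-Michael pathway and no epimerisation, and a is not α to the remaining carbonyl.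

**Step 10**
Reactants: **13**; **14** allyl bromide
Product: **15** skipped-diene methyl ester with (E)-trisubstituted e=f
Conditions: (i) Me3Al (3 equiv), Cp2ZrCl2 (0.3 equiv), ClCH2CH2Cl, 0 → 20 °C; (ii) CuCl (10 mol%), allyl bromide, THF, −30 → 20 °C
Reagents that add atoms: trimethylaluminium, C[Al](C)C (adds the f-CH3); allyl bromide (14), C=CCBr (adds d/c)
Why: Negishi Zr-catalysed syn-carboalumination puts Me on the internal alkyne carbon and Al on the terminal carbon, and Cu-catalysed SN2 allylation retains the alkene geometry, so g ends up trans to d (E).

**Step 11**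
Reactants: **15**
Product: **16** α-methylene ester (b=CH2)
Conditions: LDA (1.2 equiv), THF, −78 °C; then Me2N+=CH2 I−, −78 → 0 °C; then MeI; then DBU
Reagents that add atoms: Eschenmoser's salt, C=[N+](C)C.[I-] (adds the CH2 that is later lost as ethylene)
Why: Mannich reaction of the ester enolate followed by quaternisation and Hofmann-type elimination gives the 1,1-disubstituted acrylate needed for RCM; no stereocentre is formed and none is epimerisable.

**Step 12**
Reactants: **16**
Product: **17** 2-substituted allylic alcohol (b–CH2OH)
Conditions: DIBAL-H (2.5 equiv), CH2Cl2, −78 °C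
Reagents that add atoms: none
Why: 1,2-Reduction of the ester at low temperature leaves the alkenes and silyl ethers intact.

**Step 13**
Reactants: **17**
Product: **18** PMB ether (RCM precursor)
Conditions: NaH, PMBCl, TBAI (cat.), THF/DMF, 0 → 20 °C
Reagents that add atoms: 4-methoxybenzyl chloride, COc1ccc(CCl)cc1 (adds PMB)
Why: Williamson etherification gives a protecting group that is orthogonal to the two TBS ethers, so the late-stage acetylation can be done without lactol or lactone formation.

**Step 14**
Reactants: **18**
Product: **19** nine-membered carbocycle (Z b=c, E e=f)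
Conditions: Hoveyda–Grubbs II (10 mol%), 1,4-benzoquinone (10 mol%), toluene (0.002 M), 80 °C
Reagents that add atoms: none (ethylene is lost)
Why: Ring-closing metathesis joins the b=CH2 alkene to the c-vinyl group, and in a nine-membered ring that already contains a trans alkene the new alkene can only be Z; the quinone suppresses Ru–H isomerisation of the skipped diene, and the existing stereocentres are unaffected.

**Step 15**
Reactants: **19**
Product: **20** diol (a–CH2OH, h–OH; b–CH2OPMB)
Conditions: HF·pyridine, pyridine, THF, 0 → 20 °C (plastic vessel)
Reagents that add atoms: none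
Why: Fluoride-mediated removal of both silyl ethers leaves the PMB ether untouched.

**Step 16**
Reactants: **20**
Product: **21** primary acetate (h–OH free)
Conditions: lipase (Burkholderia cepacia lipase or CAL-B), vinyl acetate (4 equiv), MTBE, 20 °C
Reagents that add atoms: vinyl acetate, C=COC(C)=O (adds the acetyl group)
Why: Lipase-catalysed transesterification is irreversible because the enol by-product tautomerises to acetaldehyde, and the enzyme acylates the unhindered primary a–CH2OH but not the hindered secondary alcohol; no stereocentre is affected.

**Step 17**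
Reactants: **21**
Product: **22** allylic alcohol (b–CH2OH)
Conditions: DDQ (1.3 equiv), CH2Cl2 / pH 7 phosphate buffer (18:1), 0 °C, 30 min
Reagents that add atoms: none
Why: Oxidative PMB cleavage of the allylic PMB ether is fast at 0 °C under buffered conditions, and the acetate and the other alkenes survive.

**Step 18**
Reactants: **22**
Product: **23** Hydroxyacetyldictyolal
Conditions: activated MnO2 (20 equiv), CH2Cl2, 20 °C
Reagents that add atoms: none
Why: MnO2 oxidises only the allylic primary alcohol to the Z-enal; the homoallylic secondary alcohol and the acetate are inert, and the alkene geometry and all four stereocentres are retained.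

## Compound list

| No. | Name | SMILES | Role |
|---|---|---|---|
| 1 | geraniol | OC/C=C(\C)CCC=C(C)C | starting material |
| 2 | (S)-citronellol | OCC[C@@H](C)CCC=C(C)C | intermediate |
| 3 | (S)-citronellal | O=CC[C@@H](C)CCC=C(C)C | intermediate |
| 4 | (TBSO)acetaldehyde | O=CCO[Si](C)(C)C(C)(C)C | starting material |
| 5 | dimethyl malonate | COC(=O)CC(=O)OC | starting material |
| 6 | dimethyl 2-[2-(TBSO)ethylidene]malonate | COC(=O)C(=CCO[Si](C)(C)C(C)(C)C)C(=O)OC | intermediate |
| 7 | syn-Michael adduct aldehyde (i R, a R, C* S) | O=C[C@H]([C@@H](C)CCC=C(C)C)[C@@H](CO[Si](C)(C)C(C)(C)C)C(C(=O)OC)C(=O)OC | intermediate |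
| 8 | propargyl bromide | C#CCBr | starting material |
| 9 | homopropargylic alcohol, h-epimer mixture | C#CCC(O)[C@H]([C@@H](C)CCC=C(C)C)[C@@H](CO[Si](C)(C)C(C)(C)C)C(C(=O)OC)C(=O)OC | intermediate |
| 10 | ketone at h | C#CCC(=O)[C@H]([C@@H](C)CCC=C(C)C)[C@@H](CO[Si](C)(C)C(C)(C)C)C(C(=O)OC)C(=O)OC | intermediate |
| 11 | (h S)-homopropargylic alcohol | C#CC[C@H](O)[C@H]([C@@H](C)CCC=C(C)C)[C@@H](CO[Si](C)(C)C(C)(C)C)C(C(=O)OC)C(=O)OC | intermediate |
| 12 | h-OTBS malonate | C#CC[C@H](O[Si](C)(C)C(C)(C)C)[C@H]([C@@H](C)CCC=C(C)C)[C@@H](CO[Si](C)(C)C(C)(C)C)C(C(=O)OC)C(=O)OC | intermediate |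
| 13 | mono-methyl ester after Krapcho | C#CC[C@H](O[Si](C)(C)C(C)(C)C)[C@H]([C@@H](C)CCC=C(C)C)[C@@H](CO[Si](C)(C)C(C)(C)C)CC(=O)OC | intermediate |
| 14 | allyl bromide | C=CCBr | starting material |
| 15 | skipped-diene ester (E) | C=CC/C=C(\C)C[C@H](O[Si](C)(C)C(C)(C)C)[C@H]([C@@H](C)CCC=C(C)C)[C@@H](CO[Si](C)(C)C(C)(C)C)CC(=O)OC | intermediate |
| 16 | α-methylene ester | C=CC/C=C(\C)C[C@H](O[Si](C)(C)C(C)(C)C)[C@H]([C@@H](C)CCC=C(C)C)[C@@H](CO[Si](C)(C)C(C)(C)C)C(=C)C(=O)OC | intermediate |
| 17 | 2-substituted allylic alcohol | C=CC/C=C(\C)C[C@H](O[Si](C)(C)C(C)(C)C)[C@H]([C@@H](C)CCC=C(C)C)[C@@H](CO[Si](C)(C)C(C)(C)C)C(=C)CO | intermediate |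
| 18 | PMB ether, RCM precursor | C=CC/C=C(\C)C[C@H](O[Si](C)(C)C(C)(C)C)[C@H]([C@@H](C)CCC=C(C)C)[C@@H](CO[Si](C)(C)C(C)(C)C)C(=C)COCc1ccc(OC)cc1 | intermediate |
| 19 | nine-membered carbocycle (bis-TBS, PMB) | CC(C)(C)[Si](C)(C)OC[C@H]1/C(COCc2ccc(OC)cc2)=C\C/C=C(\C)C[C@H](O[Si](C)(C)C(C)(C)C)[C@@H]1[C@@H](C)CCC=C(C)C | intermediate |
| 20 | diol, PMB ether | OC[C@H]1/C(COCc2ccc(OC)cc2)=C\C/C=C(\C)C[C@H](O)[C@@H]1[C@@H](C)CCC=C(C)C | intermediate |
| 21 | primary acetate, PMB ether | CC(=O)OC[C@H]1/C(COCc2ccc(OC)cc2)=C\C/C=C(\C)C[C@H](O)[C@@H]1[C@@H](C)CCC=C(C)C | intermediate |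
| 22 | allylic alcohol acetate | CC(=O)OC[C@H]1/C(CO)=C\C/C=C(\C)C[C@H](O)[C@@H]1[C@@H](C)CCC=C(C)C | intermediate |
| 23 | Hydroxyacetyldictyolal | CC(=O)OC[C@H]1/C(C=O)=C\C/C=C(\C)C[C@H](O)[C@@H]1[C@@H](C)CCC=C(C)C | target |

## Totals

- Total steps: 18 (17 on the main line plus the Step 3 Knoevenagel on a side branch).
- Longest linear sequence: 17 steps (geraniol → Steps 1, 2, 4–18 → 23).

## Three steps most likely to fail

1. **Step 14 (RCM to the nine-membered ring).** Medium-ring closure can give oligomers or Ru–H isomerisation of the skipped diene.
   Fallback: close the ring at the c–d bond by intramolecular Pd-catalysed Stille coupling of a (Z)-alkenylstannane (from hydrostannation of the corresponding alkynoate) with the (E)-allylic carbonate made from the Negishi-derived allylic alcohol.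
2. **Step 4 (enamine Michael).** The C* (S) stereocentre may be mismatched with the catalyst, the γ-silyloxy alkylidene malonate may be unstable, and the aldehyde α-centre i is epimerisable.
   Fallback: Ireland–Claisen rearrangement of the (Z)-4-silyloxybut-2-enyl ester of (S)-citronellic acid. The i/a relationship then comes from enolate and alkene geometry, the diastereomers are separated by chromatography, and the acid is taken on via its Weinreb amide to the h-ketone.
3. **Step 7 (ketoreductase reduction).** No enzyme in the panel may give the (S)-alcohol with high selectivity on this hindered ketone, and the α-centre i may epimerise, or the free alcohol may lactonise onto the malonate.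
   Fallback: drop the oxidation–reduction and set h directly by reagent-controlled propargylation of aldehyde **7** with a chiral allenylzinc or allenylborane (double diastereodifferentiation), then continue from Step 8.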